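**Plan**

Numbering (germacrane): C1 ketone, C2=C3 enol ether, C4(=C15), C5–OH, C6–O (lactone), C7, C8–O (isobutyrate), C9, C10 (CH3, O), C11(=C13)–C12 lactone.
Cuts, in retrosynthetic order: C5–O–Si and the C8 ester; then C1–C2 and O–C10 together; C4–C5 (Morita–Baylis–Hillman with methyl vinyl ketone); C6–C7 and the lactone C–O (Barbier); C7–C11 (Morita–Baylis–Hillman with methyl acrylate); C10–Cl and C10–CH3 (lactone enolate chemistry).
Enabling feature: the 3(2H)-furanone (O, C3, C2, C1, C10) bridges C3 and C10 of the ten-membered carbocycle, so its C1–C2 bond is also a bond of the large ring. C1, C10, C9, C8 and the C8 oxygen are the atoms of a gamma-butyrolactone, so an alpha-chloro lactone serves at once as acyl donor, carrier of the C10 leaving group and mask of the C8 hydroxyl.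
Forward order: chloro lactone (C8, C9, C10, C1) → allylic bromide → cis alpha-methylene lactone (C6, C7, C11–C13) → enone methyl ketone (C2–C5, C15) → ten-membered ring and furanone in one operation → ester, desilylation.
Stereochemistry: C8 from (R)-5-(hydroxymethyl)oxolan-2-one; C10 by chlorination anti to the C8 side chain, then inversion in the key step; C7 and C6 from the Barbier step (control by C8, syn addition gives the cis-lactone); C5 by Felkin–Anh addition in the second Morita–Baylis–Hillman reaction.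

Key step: step 12

Assumption: the target is taken exactly as drawn, (5S,6R,7R,8R,10R) in the numbering above, which makes the 12,6-lactone cis-fused (H6 and H7 on the same face).

**Route**

Step 1
Reactants: 1 (5R)-5-(hydroxymethyl)oxolan-2-one
Product: 2 (5R)-5-[(triphenylmethoxy)methyl]oxolan-2-one
Conditions: Ph3CCl, Et3N, 4-(dimethylamino)pyridine (cat.), CH2Cl2, rt
Reagents that add atoms: trityl chloride, ClC(c1ccccc1)(c1ccccc1)c1ccccc1
Why: Tritylation (SN1 through the trityl cation) protects the primary alcohol and installs the bulky group that shields one face of the lactone in steps 2 and 3.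

Step 2
Reactants: 2 (5R)-5-[(triphenylmethoxy)methyl]oxolan-2-one
Product: 4 (3S,5R)-3-methyl-5-[(triphenylmethoxy)methyl]oxolan-2-one, via lithium enolate 3 (not isolated)
Conditions: LiN(i-Pr)2, THF, −78 °C; MeI, −78 → −40 °C
Reagents that add atoms: iodomethane, CI
Why: Enolate alkylation of the lactone with MeI should occur anti to the trityloxymethyl group (trans product), and since this centre is flattened again in step 3 its epimer is equally usable.

Step 3
Reactants: 4 (3S,5R)-3-methyl-5-[(triphenylmethoxy)methyl]oxolan-2-one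
Product: 6 (3S,5R)-3-chloro-3-methyl-5-[(triphenylmethoxy)methyl]oxolan-2-one, via lithium enolate 5 (not isolated)
Conditions: LiN(i-Pr)2, THF, −78 °C; C2Cl6, −78 → −30 °C
Reagents that add atoms: hexachloroethane, ClC(Cl)(Cl)C(Cl)(Cl)Cl
Why: Electrophilic chlorination of the tetrasubstituted lithium enolate should take place on the face anti to the trityloxymethyl group, as the second electrophile does in sequential dialkylations of this lactone, which places Cl trans and CH3 cis to the side chain and sets the (3S) centre that becomes C10.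

Step 4
Reactants: 6 (3S,5R)-3-chloro-3-methyl-5-[(triphenylmethoxy)methyl]oxolan-2-one
Product: 7 (3S,5R)-3-chloro-5-(hydroxymethyl)-3-methyloxolan-2-one
Conditions: AcOH–H2O (4:1), 50 °C
Reagents that add atoms: none
Why: Acidic solvolysis of the trityl ether (SN1 release of the trityl cation) frees the primary alcohol, while the tertiary chloride next to the carbonyl group resists ionisation.

Step 5
Reactants: 7 (3S,5R)-3-chloro-5-(hydroxymethyl)-3-methyloxolan-2-one
Product: 8 (2R,4S)-4-chloro-4-methyl-5-oxooxolane-2-carbaldehyde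
Conditions: Dess–Martin periodinane, CH2Cl2, 0 °C → rt; used crude
Reagents that add atoms: none
Why: Dess–Martin oxidation converts the primary alcohol to the aldehyde under neutral conditions that do not enolise the adjacent oxygen-bearing centre.

Step 6
Reactants: 8 (2R,4S)-4-chloro-4-methyl-5-oxooxolane-2-carbaldehyde; 9 methyl acrylate
Product: 10 methyl 2-{[(2R,4S)-4-chloro-4-methyl-5-oxooxolan-2-yl](hydroxy)methyl}prop-2-enoate (both carbinol epimers)
Conditions: 9 (excess, as solvent), 1,4-diazabicyclo[2.2.2]octane (0.5 equiv), rt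
Reagents that add atoms: none
Why: The Morita–Baylis–Hillman reaction of the activated alpha-acyloxy aldehyde attaches C11–C13 to C7, and the new carbinol centre, formed as a mixture, is erased in step 7.

Step 7
Reactants: 10 methyl 2-{[(2R,4S)-4-chloro-4-methyl-5-oxooxolan-2-yl](hydroxy)methyl}prop-2-enoate
Product: 11 methyl (2Z)-2-(bromomethyl)-3-[(2R,4S)-4-chloro-4-methyl-5-oxooxolan-2-yl]prop-2-enoate
Conditions: PBr3, Et2O, 0 °C
Reagents that add atoms: phosphorus tribromide, BrP(Br)Br
Why: Bromination of a Morita–Baylis–Hillman alcohol with PBr3 proceeds with allylic transposition (SN2') to the thermodynamically preferred (Z)-2-(bromomethyl)enoate, which removes the carbinol centre.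

Step 8
Reactants: 11 methyl (2Z)-2-(bromomethyl)-3-[(2R,4S)-4-chloro-4-methyl-5-oxooxolan-2-yl]prop-2-enoate; 12 2,2-dimethoxyacetaldehyde
Product: 15 (3S,5R)-3-chloro-5-[(2R,3R)-2-(dimethoxymethyl)-4-methylidene-5-oxooxolan-3-yl]-3-methyloxolan-2-one, via allylzinc bromide 13 (not isolated), via syn hydroxy ester 14 (not isolated)
Conditions: Zn dust, 12 (60% in water), THF–sat. aq. NH4Cl, rt; then camphor-10-sulfonic acid (cat.), CH2Cl2, rt
Reagents that add atoms: none
Why: The Barbier allylation runs through the gamma-carbon of allylzinc 13 in a chair transition state in which the (Z)-reagent gives the syn adduct 14 (hence the cis-lactone after acid-catalysed lactonisation), and the aldehyde is expected to attack the alkene face anti to the C8–C9 bond in the conformer that has H8 eclipsed with the double bond (allylic strain), which gives 7R and with it 6R.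

Step 9
Reactants: 15 (3S,5R)-3-chloro-5-[(2R,3R)-2-(dimethoxymethyl)-4-methylidene-5-oxooxolan-3-yl]-3-methyloxolan-2-one
Product: 16 (2R,3R)-3-[(2R,4S)-4-chloro-4-methyl-5-oxooxolan-2-yl]-4-methylidene-5-oxooxolane-2-carbaldehyde
Conditions: CF3CO2H–H2O (9:1), CH2Cl2, 0 °C → rt; used crude
Reagents that add atoms: water, O
Why: Acid hydrolysis of the dimethyl acetal unmasks the C5 aldehyde under conditions to which both lactones and the tertiary chloride are stable.

Step 10
Reactants: 16 (2R,3R)-3-[(2R,4S)-4-chloro-4-methyl-5-oxooxolan-2-yl]-4-methylidene-5-oxooxolane-2-carbaldehyde; 17 methyl vinyl ketone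
Product: 18 (3S,5R)-3-chloro-5-{(2R,3R)-2-[(1S)-1-hydroxy-2-methylidene-3-oxobutyl]-4-methylidene-5-oxooxolan-3-yl}-3-methyloxolan-2-one
Conditions: 17 (3 equiv), 1,4-diazabicyclo[2.2.2]octane (0.3 equiv), THF, 0 °C → rt
Reagents that add atoms: none
Why: The Morita–Baylis–Hillman reaction with methyl vinyl ketone forms C4–C5 and delivers the methyl ketone and the C4(15) methylene in one step, and Felkin–Anh addition anti to the C6–O bond should give the 5,6-anti (5S) alcohol.

Step 11
Reactants: 18 (3S,5R)-3-chloro-5-{(2R,3R)-2-[(1S)-1-hydroxy-2-methylidene-3-oxobutyl]-4-methylidene-5-oxooxolan-3-yl}-3-methyloxolan-2-one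
Product: 19 (3S,5R)-5-{(2R,3R)-2-[(1S)-1-(tert-butyldimethylsilyloxy)-2-methylidene-3-oxobutyl]-4-methylidene-5-oxooxolan-3-yl}-3-chloro-3-methyloxolan-2-one
Conditions: t-BuMe2SiOSO2CF3, 2,6-lutidine, CH2Cl2, −78 °C
Reagents that add atoms: tert-butyldimethylsilyl trifluoromethanesulfonate, CC(C)(C)[Si](C)(C)OS(=O)(=O)C(F)(F)F
Why: Silylation of the secondary alcohol with the silyl triflate at low temperature is faster than enol silyl ether formation at the ketone and removes the only O–H before the enolate step.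

Step 12
Reactants: 19 (3S,5R)-5-{(2R,3R)-2-[(1S)-1-(tert-butyldimethylsilyloxy)-2-methylidene-3-oxobutyl]-4-methylidene-5-oxooxolan-3-yl}-3-chloro-3-methyloxolan-2-one
Product: 22 (5S,6R,7R,8R,10R)-5-(tert-butyldimethylsilyloxy)-8-hydroxy-1-oxo-3,10-epoxygermacra-2,4(15),11(13)-trien-12,6-olide, via lithium dienolate 20 (not isolated), via chloro diketone 21 (not isolated)
Conditions: LiN(SiMe3)2 (1.05 equiv), THF, −78 °C, slow addition of 19 (final 0.001 M); −78 → 0 °C; then DMPU, rt → 40 °C
Reagents that add atoms: none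
Why: Proposed new method: LiN(SiMe3)2 removes a proton from the C2 methyl group, the only enolisable alpha-position of the ketone, and the C2 terminus of dienolate 20 adds to the C1 carbonyl of the alpha-chloro lactone, whose collapse opens the lactone, closes the ten-membered carbocycle (10-exo-trig acylation) and frees the C8 alkoxide, which is at once protonated by the far more acidic 1,3-diketone 21. The C3 enolate oxygen of 21 then displaces chloride from C10 in a 5-exo-tet closure that forms the 3(2H)-furanone and makes the sequence irreversible. The closest known reaction types are the Claisen acylation of ketone lithium enolates by lactones and the base-induced cyclisation of 4-halo-1,3-diketones to 3(2H)-furanones (the acyl variant of the Feist–Benary annulation), neither of which has been used as a macrocyclisation. C10 is the only new stereocentre and is set by inversion of the (S)-chloride from step 3 (SN2 displacement at tertiary alpha-chloro carbonyl centres is known to be invertive), which gives 10R; if an oxyallyl-type ionisation intervened, the face would instead be chosen by the ring. The step needs C1 acylation to win over attack on the methylene lactone (C12 or C13) and over bimolecular Michael addition: the chloro lactone is the most electrophilic carbonyl, the intramolecular alternatives would form eight-membered rings, and the 0.001 M concentration disfavours bimolecular paths.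

Step 13
Reactants: 22 (5S,6R,7R,8R,10R)-5-(tert-butyldimethylsilyloxy)-8-hydroxy-1-oxo-3,10-epoxygermacra-2,4(15),11(13)-trien-12,6-olide
Product: 23 (5S,6R,7R,8R,10R)-5-(tert-butyldimethylsilyloxy)-8-(2-methylpropanoyloxy)-1-oxo-3,10-epoxygermacra-2,4(15),11(13)-trien-12,6-olide
Conditions: (i-PrCO)2O, Et3N, 4-(dimethylamino)pyridine (cat.), CH2Cl2, 0 °C → rt
Reagents that add atoms: 2-methylpropanoic anhydride, CC(C)C(=O)OC(=O)C(C)C
Why: Acylation catalysed by 4-(dimethylamino)pyridine esterifies the only free hydroxyl (C8–OH) under conditions mild enough to avoid translactonisation.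

Step 14
Reactants: 23 (5S,6R,7R,8R,10R)-5-(tert-butyldimethylsilyloxy)-8-(2-methylpropanoyloxy)-1-oxo-3,10-epoxygermacra-2,4(15),11(13)-trien-12,6-olide
Product: 24 (5S,6R,7R,8R,10R)-5-hydroxy-8-(2-methylpropanoyloxy)-1-oxo-3,10-epoxygermacra-2,4(15),11(13)-trien-12,6-olide
Conditions: HF·pyridine, pyridine, THF, 0 °C → rt
Reagents that add atoms: none
Why: Fluoride-mediated cleavage of the silyl ether with buffered HF·pyridine liberates the C5 alcohol without touching the ester, the lactone or the enone units.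

**Compound list**

1 | (5R)-5-(hydroxymethyl)oxolan-2-one | OC[C@H]1CCC(=O)O1 | starting material
2 | (5R)-5-[(triphenylmethoxy)methyl]oxolan-2-one | C(c1ccccc1)(c1ccccc1)(c1ccccc1)OC[C@H]1CCC(=O)O1 | intermediate
3 | lithium enolate of 2 | C(c1ccccc1)(c1ccccc1)(c1ccccc1)OC[C@H]1CC=C(O[Li])O1 | intermediate
4 | (3S,5R)-3-methyl-5-[(triphenylmethoxy)methyl]oxolan-2-one (trans isomer) | C(c1ccccc1)(c1ccccc1)(c1ccccc1)OC[C@H]1C[C@H](C)C(=O)O1 | intermediate
5 | lithium enolate of 4 | C(c1ccccc1)(c1ccccc1)(c1ccccc1)OC[C@H]1CC(C)=C(O[Li])O1 | intermediate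
6 | (3S,5R)-3-chloro-3-methyl-5-[(triphenylmethoxy)methyl]oxolan-2-one (Cl trans, CH3 cis to the side chain) | C(c1ccccc1)(c1ccccc1)(c1ccccc1)OC[C@H]1C[C@](C)(Cl)C(=O)O1 | intermediate
7 | (3S,5R)-3-chloro-5-(hydroxymethyl)-3-methyloxolan-2-one | OC[C@H]1C[C@](C)(Cl)C(=O)O1 | intermediate
8 | (2R,4S)-4-chloro-4-methyl-5-oxooxolane-2-carbaldehyde | O=C[C@H]1C[C@](C)(Cl)C(=O)O1 | intermediate
9 | methyl acrylate | C=CC(=O)OC | starting material
10 | methyl 2-{[(2R,4S)-4-chloro-4-methyl-5-oxooxolan-2-yl](hydroxy)methyl}prop-2-enoate (both carbinol epimers) | C=C(C(=O)OC)C(O)[C@H]1C[C@](C)(Cl)C(=O)O1 | intermediate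
11 | methyl (2Z)-2-(bromomethyl)-3-[(2R,4S)-4-chloro-4-methyl-5-oxooxolan-2-yl]prop-2-enoate | COC(=O)/C(CBr)=C/[C@H]1C[C@](C)(Cl)C(=O)O1 | intermediate
12 | 2,2-dimethoxyacetaldehyde | COC(OC)C=O | starting material
13 | allylzinc bromide derived from 11 | COC(=O)/C(C[Zn]Br)=C/[C@H]1C[C@](C)(Cl)C(=O)O1 | intermediate
14 | methyl (3S,4R)-3-[(2R,4S)-4-chloro-4-methyl-5-oxooxolan-2-yl]-4-hydroxy-5,5-dimethoxy-2-methylidenepentanoate (syn adduct) | C=C(C(=O)OC)[C@@H]([C@@H](O)C(OC)OC)[C@H]1C[C@](C)(Cl)C(=O)O1 | intermediate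
15 | (3S,5R)-3-chloro-5-[(2R,3R)-2-(dimethoxymethyl)-4-methylidene-5-oxooxolan-3-yl]-3-methyloxolan-2-one (cis-lactone) | C=C1C(=O)O[C@@H](C(OC)OC)[C@H]1[C@H]2C[C@](C)(Cl)C(=O)O2 | intermediate
16 | (2R,3R)-3-[(2R,4S)-4-chloro-4-methyl-5-oxooxolan-2-yl]-4-methylidene-5-oxooxolane-2-carbaldehyde | C=C1C(=O)O[C@@H](C=O)[C@H]1[C@H]2C[C@](C)(Cl)C(=O)O2 | intermediate
17 | methyl vinyl ketone (but-3-en-2-one) | CC(=O)C=C | starting material
18 | (3S,5R)-3-chloro-5-{(2R,3R)-2-[(1S)-1-hydroxy-2-methylidene-3-oxobutyl]-4-methylidene-5-oxooxolan-3-yl}-3-methyloxolan-2-one | C=C1C(=O)O[C@@H]([C@@H](O)C(=C)C(C)=O)[C@H]1[C@H]2C[C@](C)(Cl)C(=O)O2 | intermediate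
19 | (3S,5R)-5-{(2R,3R)-2-[(1S)-1-(tert-butyldimethylsilyloxy)-2-methylidene-3-oxobutyl]-4-methylidene-5-oxooxolan-3-yl}-3-chloro-3-methyloxolan-2-one | C=C1C(=O)O[C@@H]([C@@H](O[Si](C)(C)C(C)(C)C)C(=C)C(C)=O)[C@H]1[C@H]2C[C@](C)(Cl)C(=O)O2 | intermediate
20 | lithium dienolate of 19 (enolate at C2) | C=C1C(=O)O[C@@H]([C@@H](O[Si](C)(C)C(C)(C)C)C(=C)C(=C)O[Li])[C@H]1[C@H]2C[C@](C)(Cl)C(=O)O2 | intermediate
21 | (5S,6R,7R,8R,10S)-5-(tert-butyldimethylsilyloxy)-10-chloro-8-hydroxy-1,3-dioxogermacra-4(15),11(13)-dien-12,6-olide (drawn neutral; present as its lithium enolate) | C=C1C(=O)O[C@@H]2[C@H]1[C@H](O)C[C@](C)(Cl)C(=O)CC(=O)C(=C)[C@@H]2O[Si](C)(C)C(C)(C)C | intermediate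
22 | (5S,6R,7R,8R,10R)-5-(tert-butyldimethylsilyloxy)-8-hydroxy-1-oxo-3,10-epoxygermacra-2,4(15),11(13)-trien-12,6-olide | C=C1C(=O)O[C@@H]2[C@H]1[C@H](O)C[C@@]1(C)OC(=CC1=O)C(=C)[C@@H]2O[Si](C)(C)C(C)(C)C | intermediate
23 | (5S,6R,7R,8R,10R)-5-(tert-butyldimethylsilyloxy)-8-(2-methylpropanoyloxy)-1-oxo-3,10-epoxygermacra-2,4(15),11(13)-trien-12,6-olide | C=C1C(=O)O[C@@H]2[C@H]1[C@H](OC(=O)C(C)C)C[C@@]1(C)OC(=CC1=O)C(=C)[C@@H]2O[Si](C)(C)C(C)(C)C | intermediate
24 | (5S,6R,7R,8R,10R)-5-hydroxy-8-(2-methylpropanoyloxy)-1-oxo-3,10-epoxygermacra-2,4(15),11(13)-trien-12,6-olide | C=C1C(=O)O[C@@H]2[C@H]1[C@H](OC(=O)C(C)C)C[C@@]1(C)OC(=CC1=O)C(=C)[C@@H]2O | target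

**Step count and risks**

Total step count: 14. Longest linear sequence: 14 steps (1 → 24); 9, 12 and 17 are commercial and enter directly.

Steps most likely to fail:

Step 12 (bears the label "Proposed new method"). Processes at risk: bimolecular Michael addition of dienolate 20 to the enone or methylene lactone of a second molecule (oligomerisation) may outrun the ten-membered acylation, and the closure at C10 may ionise instead of inverting. Fallback (sets out from 6, 12, 17 and 9; comes back at 23): the same two bonds are made bimolecularly, before any methylene lactone exists, and the ten-membered ring is closed last by an intramolecular Barbier allylation–lactonisation between C6 and C7, a ring closure known for germacranolides. Morita–Baylis–Hillman reaction of 17 with 12 (1,4-diazabicyclo[2.2.2]octane) gives racemic 3-(1-hydroxy-2,2-dimethoxyethyl)but-3-en-2-one F1, which is silylated (t-BuMe2SiOSO2CF3, 2,6-lutidine) to the silyl ether F2. Its lithium enolate F3 (LiN(SiMe3)2, THF, −78 °C) is acylated by lactone 6 to the open-chain chloro diketone F4, and K2CO3 in DMF closes this to the furanone alcohol F5, at which point the (5S) diastereomer is separated from its C5 epimer by chromatography. Acylation with isobutyric anhydride gives the isobutyrate F6, ZnBr2 in CH2Cl2 removes the trityl group to give the primary alcohol F7, and Dess–Martin oxidation gives the aldehyde F8. As in steps 6 and 7, reaction with 9 gives the allylic alcohol F9 and PBr3 the (Z)-allylic bromide F10; aqueous CF3CO2H then unmasks the C6 aldehyde F11. Zn dust in THF–aqueous NH4Cl at high dilution closes the ring to the hydroxy ester F12, which lactonises with camphor-10-sulfonic acid to 23.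

Step 8. Process at risk: poor facial selectivity of the allylzinc addition with respect to the C8 centre, or loss of syn selectivity, either of which would give C6/C7 diastereomers of the lactone. Fallback (sets out from 11; comes back at 16): the facial sense is taken from the aldehyde instead, using an alpha-alkoxy aldehyde whose Felkin–Anh preference fixes C6 and whose extra carbon is cut out afterwards. Zn-mediated Barbier reaction of 11 with commercial (S)-2,2-dimethyl-1,3-dioxolane-4-carbaldehyde gives the syn,anti hydroxy ester F13, which lactonises to the cis-lactone acetonide F14. Aqueous AcOH removes the acetonide to give the diol F15, and NaIO4 cleaves the diol to aldehyde 16.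

Step 10. Process at risk: epimerisation at C6 of the alpha-acyloxy aldehyde by the amine catalyst, poor facial selectivity in the reversible aldol stage, and elimination of HCl from the chloro lactone on long exposure to base. Fallback (sets out from 16 and 17; comes back at 18): a stoichiometric, non-basic conjugate addition–aldol–elimination sequence replaces the amine catalysis. Me2AlSePh adds to 17 at −78 °C, and the resulting aluminium enolate adds to 16 under kinetic control to give the beta-hydroxy selenide F16. H2O2 oxidises this to the selenoxide F17, which undergoes syn elimination at rt to 18.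

**Further compounds**

F1 | step 12 | racemic 3-(1-hydroxy-2,2-dimethoxyethyl)but-3-en-2-one | CC(=O)C(=C)C(O)C(OC)OC
F2 | step 12 | racemic 3-[1-(tert-butyldimethylsilyloxy)-2,2-dimethoxyethyl]but-3-en-2-one | CC(=O)C(=C)C(O[Si](C)(C)C(C)(C)C)C(OC)OC
F3 | step 12 | lithium enolate of F2 | C=C(O[Li])C(=C)C(O[Si](C)(C)C(C)(C)C)C(OC)OC
F4 | step 12 | open-chain chloro diketone from F3 and 6 (both C5 epimers; 8R,10S) | C(c1ccccc1)(c1ccccc1)(c1ccccc1)OC[C@H](O)C[C@](C)(Cl)C(=O)CC(=O)C(=C)C(O[Si](C)(C)C(C)(C)C)C(OC)OC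
F5 | step 12 | furanone alcohol: 2-methyl-2-[2-hydroxy-3-(triphenylmethoxy)propyl]-5-[3-(tert-butyldimethylsilyloxy)-4,4-dimethoxybut-1-en-2-yl]furan-3(2H)-one, (5S,8R,10R) in germacrane numbering | C[C@]1(C[C@@H](O)COC(c2ccccc2)(c2ccccc2)c2ccccc2)OC(=CC1=O)C(=C)[C@H](O[Si](C)(C)C(C)(C)C)C(OC)OC
F6 | step 12 | 8-isobutyrate of F5 | C[C@]1(C[C@@H](OC(=O)C(C)C)COC(c2ccccc2)(c2ccccc2)c2ccccc2)OC(=CC1=O)C(=C)[C@H](O[Si](C)(C)C(C)(C)C)C(OC)OC
F7 | step 12 | primary alcohol from detritylation of F6 | C[C@]1(C[C@@H](OC(=O)C(C)C)CO)OC(=CC1=O)C(=C)[C@H](O[Si](C)(C)C(C)(C)C)C(OC)OC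
F8 | step 12 | C7 aldehyde from F7 | C[C@]1(C[C@@H](OC(=O)C(C)C)C=O)OC(=CC1=O)C(=C)[C@H](O[Si](C)(C)C(C)(C)C)C(OC)OC
F9 | step 12 | Morita–Baylis–Hillman alcohol from F8 and 9 (both carbinol epimers) | C[C@]1(C[C@@H](OC(=O)C(C)C)C(O)C(=C)C(=O)OC)OC(=CC1=O)C(=C)[C@H](O[Si](C)(C)C(C)(C)C)C(OC)OC
F10 | step 12 | (Z)-allylic bromide from F9 | C[C@]1(C[C@@H](OC(=O)C(C)C)/C=C(\CBr)C(=O)OC)OC(=CC1=O)C(=C)[C@H](O[Si](C)(C)C(C)(C)C)C(OC)OC
F11 | step 12 | C6 aldehyde from acetal hydrolysis of F10 | C[C@]1(C[C@@H](OC(=O)C(C)C)/C=C(\CBr)C(=O)OC)OC(=CC1=O)C(=C)[C@H](O[Si](C)(C)C(C)(C)C)C=O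
F12 | step 12 | ring-closed hydroxy ester (ten-membered ring, C6–OH, methyl 2-propenoate on C7) | COC(=O)C(=C)[C@@H]1[C@H](OC(=O)C(C)C)C[C@@]2(C)OC(=CC2=O)C(=C)[C@H](O[Si](C)(C)C(C)(C)C)[C@@H]1O
F13 | step 8 | syn,anti hydroxy ester from 11 and (S)-2,2-dimethyl-1,3-dioxolane-4-carbaldehyde | C=C(C(=O)OC)[C@@H]([C@@H](O)[C@@H]1COC(C)(C)O1)[C@H]2C[C@](C)(Cl)C(=O)O2
F14 | step 8 | cis-lactone acetonide (dioxolanyl group on C6) | C=C1C(=O)O[C@@H]([C@@H]2COC(C)(C)O2)[C@H]1[C@H]3C[C@](C)(Cl)C(=O)O3
F15 | step 8 | cis-lactone diol (1,2-dihydroxyethyl group on C6) | C=C1C(=O)O[C@@H]([C@@H](O)CO)[C@H]1[C@H]2C[C@](C)(Cl)C(=O)O2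
F16 | step 10 | beta-hydroxy selenide: 18 with C4H–CH2SePh in place of C4=CH2 (both C4 epimers) | C=C1C(=O)O[C@@H]([C@@H](O)C(C[Se]c2ccccc2)C(C)=O)[C@H]1[C@H]3C[C@](C)(Cl)C(=O)O3
F17 | step 10 | selenoxide of F16 | C=C1C(=O)O[C@@H]([C@@H](O)C(C[Se](=O)c2ccccc2)C(C)=O)[C@H]1[C@H]3C[C@](C)(Cl)C(=O)O3
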